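Compound numbers 1–11 are those of the steps and the compound list; A and F labels are defined in the last block.

## Analysis of the target

The target 11 is a neoflavone: a coumarin in which benzene ring A (C4a, C5 to C8, C8a) is fused to the α-pyranone ring C (O1, C2, C3, C4), and C4 carries ring B, a 3-hydroxy-4-methoxyphenyl group. It has no stereocentre, and because ring B bears only hydrogen at C2' and C6', the C4–C1' axis rotates freely, so there is no stereochemical problem. Ring A carries methoxy groups at C5, C7 and C8 and one hydrogen at C6; with O1 it is a 1,2,3,5-tetraoxygenated benzene, electron-rich and easily oxidised. The sensitive groups are the lactone (opened reversibly by hydroxide), the free phenol at C3', and the aryl methyl ethers, which strong Lewis acids can cleave. The difficulty lies in placing the oxygens and in crowding: of six oxygens on the two benzene rings, one (O1) must enter the lactone and one (at C3') must stay free, the 5,7,8 pattern must be obtained and not the 5,6,7 isomer, and C4 is peri to the C5 methoxy group, so any bond made at C4 is hindered. The plan rests on the fact that C4 is bonded to C4a, C1' and C3 and bears no hydrogen. It is therefore at the oxidation level of a diaryl ketone carbon, so C3=C4 can come from olefination of a 2-hydroxybenzophenone whose phenol is O1, with C2 and C3 delivered together as a two-carbon ylide. The four oxygens of ring A then map onto 1,2,3,5-tetramethoxybenzene (4), whose two unsubstituted positions are equivalent.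

## Retrosynthetic reasoning

The last operation is removal of a protecting group, so the first cut is the O–S bond at C3': 11 goes back to the methanesulfonate 9. The phenol cannot go unprotected through a Lewis-acid acylation, and benzyl or silyl ethers would not survive that acid. A sulfonate does, and it also deactivates ring B so that the acid chloride 3 cannot acylate itself. The forward step must cleave the sulfonate with hydroxide without losing the lactone. The lactone will open to the coumarinate 10, but 10 keeps its cis geometry and recloses on acidification.

Ring C is opened next by cutting C3=C4 and O1–C2, which leads to the 2-hydroxybenzophenone 6 and the two-carbon ylide 7. The cut is placed at C4 because, as a ketone carbon, it can be made by aromatic acylation, so the crowded C4–C4a and C4–C1' bonds are in place before the ring is closed. The other classical cut, at C4–C4a with a phenol and a β-keto ester, would need a ring A phenol in which one of four oxygens is already free and would form the hindered peri bond under strong acid. In the forward direction the phenol of 6 is expected to exchange with the ester group of 7 to give the tethered ylide 8. This turns olefination of a hindered, electron-rich ketone into a six-membered ring closure that delivers 9 directly.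

The benzophenone 6 is cut at the bond between the carbonyl carbon and ring A (the future C4–C4a bond) and, in the same operation, at the O–CH3 bond of the methoxy group that becomes O1. This leads to 3 and 4. The cut is made on the ring A side because 4 has a mirror plane through C2 and C5 that makes its two free positions identical, so acylation can give only the tetramethoxy ketone 5. All four ring A oxygens then come from one stock compound, and O1 is differentiated without a protecting group. The forward reaction must acylate once and then remove only the methyl of the ortho-methoxy squeezed between the carbonyl and the neighbouring methoxy, which places the hydroxyl next to the future C8 methoxy.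

The acid chloride 3 goes back through the C–Cl bond to the acid 2 and through the O–S bond to isovanillic acid 1, which already has the hydroxyl and methoxy groups of ring B in the right positions. Sulfonylation comes first so that the phenol is masked before the acyl group is activated.

## Alternatives that were turned down

Alternative 1: Ring A is built last, on a preformed ring C, by cutting C5–C4a and tracing C5 to C8 back to a four-membered ring.
- **Forward key step:** the precursor is the hydroxycyclobutenone A2, whose carbinol carbon carries a dihydropyran with ring B at C4 and an orthoester at C2. Heating A2 should open the cyclobutenone to a dienylketene, whose ketene carbon closes onto C5 of the dihydropyran; enolisation then gives the chromane hydroquinone A1.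
- **For:** the position of every ring A oxygen is dictated by the cyclobutenone, and no ether needs selective cleavage. On regiochemical certainty this plan is stronger than the chosen one.
- **Against:** A1 is far from 11. Its oxidation-prone hydroquinone must be methylated twice, the orthoester hydrolysed, C3–C4 dehydrogenated and the silyl ether removed. The C4 stereocentre is made only to be destroyed. A2 needs a regioselective addition of a metalated ring C fragment to an unsymmetrical cyclobutenedione, both of which must first be prepared.
- **Comparison:** roughly twice as many operations. The chosen route offers a purchased ring A, the correct oxidation level of ring C at ring closure, and five steps.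

Alternative 2: C3 is removed as a single carbon; cutting C2–C3 and C3–C4 contracts ring C to the benzofuranone A4.
- **Forward key step:** A4 is silylated to the 2-silyloxybenzofuran A5. A dibromo-substituted carbene, generated under strongly basic conditions, adds to its C2=C3 bond, and the bromocyclopropane opens with loss of bromide and silyl to give the 3-bromocoumarin A3.
- **For:** the pyranone arrives at the right oxidation level and no hindered ketone has to be olefinated. A single hydrogenolysis could remove bromine and benzyl together; here it is at least as economical as the chosen end-game.
- **Against:** A4 must be made from the phenol A6, which is not a stock compound, so the oxygen differentiation problem moves to the start and costs separate steps. The key step is the least secure of the four plans. A5 is a tetrasubstituted, electron-rich enol ether, the alkoxide base can desilylate it to an enolate that is alkylated instead of cyclopropanated, and the carbene can attack ring A. An extra C–Br bond must be reduced.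
- **Comparison:** the chosen route closes the same ring by an established reaction class and introduces no atom that must later be removed.

Alternative 3: O1 is taken out of ring C by cutting O1–C8a and O1–C2, leaving the indanone A8.
- **Forward key step:** a peracid adds to the ketone of A8, and the electron-rich ring A carbon migrates to oxygen (Baeyer–Villiger), giving the dihydrocoumarin A7.
- **For:** A8 can be traced to the cheap arene A9 by acid-mediated hydroarylation and cyclisation. O1 is inserted by a rearrangement with a predictable migratory preference, so the 5,7,8 pattern needs no selective ether cleavage. On this point it is as strong as or stronger than the chosen plan.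
- **Against:** A7 is at the wrong oxidation level, so C3–C4 must be dehydrogenated with a quinone oxidant or by halogenation–elimination in the presence of a very electron-rich ring A. The peracid can also oxidise ring A. The C4 stereocentre is made and then destroyed. About seven steps are needed.
- **Comparison:** the chosen route takes the unsaturation directly from the ketone oxidation level and finishes in five steps. In place of the certainty of oxygen insertion it relies on the inherent preference of chelation-assisted ether cleavage.

Key step: step 4

Remark on the chemistry: 4 and 7 are taken as purchasable. Step 4 is written through the tethered ylide 8; a competing direct olefination would lead to the same product.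

## Route

Step 1
Reactants: 1 isovanillic acid (3-hydroxy-4-methoxybenzoic acid)
Product: 2 4-methoxy-3-(methylsulfonyloxy)benzoic acid
Conditions: MsCl (1.5 equiv), 2 M NaOH (aq, 3.5 equiv), THF, 0 °C; then 2 M HCl to pH 1
Reagents that add atoms: methanesulfonyl chloride, CS(=O)(=O)Cl
Why: Schotten–Baumann O-sulfonylation; the phenoxide of the dianion is the better nucleophile, and any carboxylic–sulfonic mixed anhydride is hydrolysed back to the carboxylate in the aqueous base, so only the aryl mesylate persists and the acid precipitates on acidification.

Step 2
Reactants: 2 4-methoxy-3-(methylsulfonyloxy)benzoic acid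
Product: 3 4-methoxy-3-(methylsulfonyloxy)benzoyl chloride
Conditions: (COCl)2 (1.5 equiv), DMF (cat.), CH2Cl2, 0 °C to rt; concentrate, use crude
Reagents that add atoms: oxalyl chloride, ClC(=O)C(=O)Cl
Why: Acid chloride formation through the DMF-derived chloroiminium catalyst; the aryl mesylate and the methyl ether are inert and all by-products are volatile.

Step 3
Reactants: 3 4-methoxy-3-(methylsulfonyloxy)benzoyl chloride; 4 1,2,3,5-tetramethoxybenzene
Product: 6 (2-hydroxy-3,4,6-trimethoxyphenyl)(4-methoxy-3-methylsulfonyloxyphenyl)methanone, via tetramethoxybenzophenone 5 (not isolated)
Conditions: AlCl3 (3 equiv), Et2O, 0 °C to rt, then reflux; ice/2 M HCl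
Reagents that add atoms: none
Why: Friedel–Crafts aroylation at one of the two equivalent free positions of 4 can give only 5, and the acyl group blocks a second attack; aluminium bound to the carbonyl oxygen then chelates an ortho-methoxy oxygen and chloride removes its methyl group (chelation-assisted ortho-demethylation), preferentially at the methoxy wedged between the carbonyl and a second methoxy, which is twisted out of the ring plane, more basic, and relieved of strain on cleavage. The aryl mesylate and the non-chelated ethers should be inert.

Step 4
Reactants: 6 (2-hydroxy-3,4,6-trimethoxyphenyl)(4-methoxy-3-methylsulfonyloxyphenyl)methanone; 7 ethyl (triphenylphosphoranylidene)acetate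
Product: 9 4-(4-methoxy-3-methylsulfonyloxyphenyl)-5,7,8-trimethoxycoumarin, via aryl ester ylide 8 (not isolated)
Conditions: Ph3P=CHCO2Et (3 equiv), toluene, reflux, Ar; PhNEt2, 200 °C if conversion stalls
Reagents that add atoms: none
Why: This is the tandem Wittig olefination–lactonisation of a 2-hydroxyaryl ketone with an ester-stabilised ylide, the established way from 2-hydroxybenzophenones to 4-arylcoumarins. At reflux the phenol of 6 exchanges with the ethoxy group of 7 (proton transfer to the ylide carbon makes the ester a phosphonium-activated acyl donor and ethanol leaves), which forms O1–C2 and gives the tethered ylide 8. In 8 the ylide carbon sits next to the ketone and adds to it in a 6-exo-trig closure, the C=O bond being exocyclic to the forming ring O1–C2–C3–C4–C4a–C8a. The resulting oxaphosphetane collapses with loss of Ph3PO and forms C3=C4, driven by the P=O bond and the aromatic pyranone. Any direct intermolecular olefination that competes gives an open hydroxy acrylate whose Z isomer lactonises to the same ring, so both courses converge on 9. No stereocentre is formed and the double-bond geometry is fixed by the ring. No regiochemical choice arises because 6 has one ketone and one phenol; the chemoselectivity needed is inertness of the mesylate and the methyl ethers, which a neutral stabilised ylide secures. The carbonyl is shielded by two ortho substituents on ring A and deactivated by the donor groups, which is why high temperature and the intramolecular pathway are relied on.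

Step 5
Reactants: 9 4-(4-methoxy-3-methylsulfonyloxyphenyl)-5,7,8-trimethoxycoumarin
Product: 11 3'-hydroxy-5,7,8,4'-tetramethoxy-4-phenylcoumarin, via tripotassium coumarinate 10 (not isolated)
Conditions: 2 M KOH (aq, 6 equiv), 1,4-dioxane, 80 °C, Ar, dark; then 2 M HCl to pH 1, rt
Reagents that add atoms: none
Why: Hydroxide cleaves the S–O bond of the aryl mesylate and frees the 3'-phenoxide while the lactone opens to the Z-configured coumarinate 10 (saponification); 10 cannot isomerise thermally in the dark, so acidification returns phenol and carboxylic acid cis to each other and they relactonise spontaneously. The four aryl methyl ethers are inert to aqueous hydroxide.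

## Compound list

1 | isovanillic acid (3-hydroxy-4-methoxybenzoic acid) | COc1ccc(C(=O)O)cc1O | starting material
2 | 4-methoxy-3-(methylsulfonyloxy)benzoic acid | COc1ccc(C(=O)O)cc1OS(C)(=O)=O | intermediate
3 | 4-methoxy-3-(methylsulfonyloxy)benzoyl chloride | COc1ccc(C(Cl)=O)cc1OS(C)(=O)=O | intermediate
4 | 1,2,3,5-tetramethoxybenzene | COc1cc(OC)c(OC)c(OC)c1 | starting material
5 | (4-methoxy-3-methylsulfonyloxyphenyl)(2,3,4,6-tetramethoxyphenyl)methanone | COc1ccc(C(=O)c2c(OC)c(OC)c(OC)cc2OC)cc1OS(C)(=O)=O | intermediate
6 | (2-hydroxy-3,4,6-trimethoxyphenyl)(4-methoxy-3-methylsulfonyloxyphenyl)methanone | COc1ccc(C(=O)c2c(O)c(OC)c(OC)cc2OC)cc1OS(C)(=O)=O | intermediate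
7 | ethyl (triphenylphosphoranylidene)acetate | CCOC(=O)C=P(c1ccccc1)(c1ccccc1)c1ccccc1 | starting material
8 | 2-(4-methoxy-3-methylsulfonyloxybenzoyl)-3,5,6-trimethoxyphenyl (triphenylphosphoranylidene)acetate | COc1ccc(C(=O)c2c(OC(=O)C=P(c3ccccc3)(c3ccccc3)c3ccccc3)c(OC)c(OC)cc2OC)cc1OS(C)(=O)=O | intermediate
9 | 4-(4-methoxy-3-methylsulfonyloxyphenyl)-5,7,8-trimethoxycoumarin | COc1ccc(-c2cc(=O)oc3c(OC)c(OC)cc(OC)c23)cc1OS(C)(=O)=O | intermediate
10 | tripotassium (Z)-3-(4-methoxy-3-oxidophenyl)-3-(3,4,6-trimethoxy-2-oxidophenyl)prop-2-enoate | [O-]C(=O)/C=C(/c1ccc(OC)c([O-])c1)c1c([O-])c(OC)c(OC)cc1OC.[K+].[K+].[K+] | intermediate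
11 | 3'-hydroxy-5,7,8,4'-tetramethoxy-4-phenylcoumarin (4-(3-hydroxy-4-methoxyphenyl)-5,7,8-trimethoxy-2H-chromen-2-one) | COc1ccc(-c2cc(=O)oc3c(OC)c(OC)cc(OC)c23)cc1O | target

## Step count and risk

Total step count: 5. Longest linear sequence: 5 steps (1 → 2 → 3 → 6 → 9 → 11); 4 and 7 are bought.

Least certain steps:

**Step 4 (key step).** The most likely failure is sluggish or incomplete olefination, because the carbonyl is shielded by two ortho substituents on ring A and deactivated by the chelated hydroxyl and the donor methoxy groups. The forcing temperature then favours slow loss of the ylide over ring closure. Fallback: setting out from 6, the phenol is esterified with diethylphosphonoacetic acid (DCC, DMAP cat., CH2Cl2) to give the aryl diethylphosphonoacetate F1. This is closed by an intramolecular Horner–Wadsworth–Emmons reaction under mild base (LiCl, DBU, MeCN, rt to 60 °C), which returns to the route at 9. The nucleophile is then a pre-tethered, more reactive phosphonate carbanion formed at low temperature, and no ester exchange with a stabilised ylide is needed.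

**Step 3.** The risk is loss of control over the ether cleavage: removal of the other ortho-methoxy, of both, or incomplete cleavage. The same excess of AlCl3 must drive both a slow aroylation and the demethylation. The regiochemistry of 6 is to be confirmed before it is carried on. Fallback: setting out from 2 and 4, the acid is activated with trifluoroacetic anhydride as the mixed anhydride F2, which acylates 4 without a metal Lewis acid (CH2Cl2, cat. H3PO4, rt), and 5 is isolated. A separate chelation-controlled cleavage with BCl3 (1.1 equiv, CH2Cl2, −78 to 0 °C) then returns to the route at 6. Bond formation and ether cleavage are thereby controlled independently.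

**Step 5.** Degradation may occur during the basic cleavage: the ring-opened, electron-rich phenoxide 10 can be oxidised by traces of air, double-bond isomerisation of the open acrylate would block reclosure, and conditions mild enough to avoid both may leave the sulfonate partly intact. Fallback: setting out from 6, the mesylate is removed at the benzophenone stage, where there is no lactone (KOH, aq. MeOH, reflux, Ar), to give the dihydroxybenzophenone F3. F3 is heated with 7 (4 equiv, toluene or PhNEt2) and should close through the tethered ylide F4 directly to 11, where the fallback rejoins the route. Free phenols are tolerated in this olefination–lactonisation, and no base treatment of a coumarin remains.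

**Step 1.** Sulfonylation may be incomplete because the sulfonyl chloride is hydrolysed competitively in the aqueous base, and reaction at the carboxylate may give anhydride by-products. Fallback: setting out from 1, the carboxylate is alkylated selectively to benzyl 3-hydroxy-4-methoxybenzoate F5 (BnBr, KHCO3, DMF). The phenol is mesylated under anhydrous conditions to the benzyl ester mesylate F6 (MsCl, Et3N, CH2Cl2, 0 °C). Hydrogenolysis (H2, Pd/C, EtOAc) then returns to the route at 2.

## Further compounds

F1 | step 4 | 2-(4-methoxy-3-methylsulfonyloxybenzoyl)-3,5,6-trimethoxyphenyl 2-(diethoxyphosphoryl)acetate | CCOP(=O)(OCC)CC(=O)Oc1c(OC)c(OC)cc(OC)c1C(=O)c1ccc(OC)c(OS(C)(=O)=O)c1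
F2 | step 3 | 4-methoxy-3-(methylsulfonyloxy)benzoic trifluoroacetic anhydride | COc1ccc(C(=O)OC(=O)C(F)(F)F)cc1OS(C)(=O)=O
F3 | step 5 | (2-hydroxy-3,4,6-trimethoxyphenyl)(3-hydroxy-4-methoxyphenyl)methanone | COc1ccc(C(=O)c2c(O)c(OC)c(OC)cc2OC)cc1O
F4 | step 5 | 2-(3-hydroxy-4-methoxybenzoyl)-3,5,6-trimethoxyphenyl (triphenylphosphoranylidene)acetate | COc1ccc(C(=O)c2c(OC(=O)C=P(c3ccccc3)(c3ccccc3)c3ccccc3)c(OC)c(OC)cc2OC)cc1O
F5 | step 1 | benzyl 3-hydroxy-4-methoxybenzoate | COc1ccc(C(=O)OCc2ccccc2)cc1O
F6 | step 1 | benzyl 4-methoxy-3-(methylsulfonyloxy)benzoate | COc1ccc(C(=O)OCc2ccccc2)cc1OS(C)(=O)=O
A1 | alternative 1 | 2,2,7-trimethoxy-4-[4-methoxy-3-(triisopropylsilyloxy)phenyl]chromane-5,8-diol (racemic, one enantiomer drawn) | COc1cc(O)c2c(c1O)OC(OC)(OC)C[C@@H]2c1ccc(OC)c(O[Si](C(C)C)(C(C)C)C(C)C)c1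
A2 | alternative 1 | 4-hydroxy-3-methoxy-4-{2,2-dimethoxy-4-[4-methoxy-3-(triisopropylsilyloxy)phenyl]-3,4-dihydro-2H-pyran-6-yl}cyclobut-2-en-1-one (racemic diastereomer mixture, one isomer drawn) | COC1=CC(=O)[C@]1(O)C1=C[C@@H](c2ccc(OC)c(O[Si](C(C)C)(C(C)C)C(C)C)c2)CC(OC)(OC)O1
A3 | alternative 2 | 4-(3-benzyloxy-4-methoxyphenyl)-3-bromo-5,7,8-trimethoxycoumarin | COc1ccc(-c2c(Br)c(=O)oc3c(OC)c(OC)cc(OC)c23)cc1OCc1ccccc1
A4 | alternative 2 | 3-(3-benzyloxy-4-methoxyphenyl)-4,6,7-trimethoxybenzofuran-2(3H)-one (racemic, one enantiomer drawn) | COc1ccc([C@H]2C(=O)Oc3c(OC)c(OC)cc(OC)c32)cc1OCc1ccccc1
A5 | alternative 2 | 3-(3-benzyloxy-4-methoxyphenyl)-2-(tert-butyldimethylsilyloxy)-4,6,7-trimethoxybenzofuran | COc1ccc(-c2c(O[Si](C)(C)C(C)(C)C)oc3c(OC)c(OC)cc(OC)c23)cc1OCc1ccccc1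
A6 | alternative 2 | 2,3,5-trimethoxyphenol | COc1cc(O)c(OC)c(OC)c1
A7 | alternative 3 | 4-(4-methoxy-3-methylsulfonyloxyphenyl)-5,7,8-trimethoxychroman-2-one (racemic, one enantiomer drawn) | COc1ccc([C@H]2CC(=O)Oc3c(OC)c(OC)cc(OC)c23)cc1OS(C)(=O)=O
A8 | alternative 3 | 3-(4-methoxy-3-methylsulfonyloxyphenyl)-4,6,7-trimethoxyindan-1-one (racemic, one enantiomer drawn) | COc1ccc([C@H]2CC(=O)c3c(OC)c(OC)cc(OC)c32)cc1OS(C)(=O)=O
A9 | alternative 3 | 1,2,4-trimethoxybenzene | COc1ccc(OC)c(OC)c1
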